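The route rests on closing the ten-membered ring at C3–C4 (briarane numbering) by alkylation. In one operation the caesium enolate of a C2 β-keto sulfone, which can enolise only toward C3 because C1 is quaternary, displaces the primary chloride at C4, allylic to the Z-C5=C6 alkene; this forms the C1–C10 carbocycle and keeps a C2 ketone for the last acetoxy centre. The precursor is the cyclohexene (C1, C10–C14) bearing the finished C7–C8–C17–C19 butyrolactone arm at C10 and the sulfonylacetyl group at C1; its C8 and C9 oxygens are silylated, so that the hydroxyl at C8 cannot close a six-membered ether onto C4.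

Key step: step 29

Remark: briarane numbering is used for all positions; C9 is carried as a protected carbinol of defined but immaterial configuration (9R, as the aldol delivers it) because it ends as the ketone; NAP = naphthalen-2-ylmethyl, DMB = 3,4-dimethoxybenzyl, Men = (1S,2R,5S)-menthyl.

**Step 1**
Reactants: 1 5-hydroxyfuran-2(5H)-one; 2 (1S,2R,5S)-(+)-menthol
Product: 3 (5S)-5-(Men-oxy)furan-2(5H)-one
Conditions: CSA (cat.), toluene, reflux, Dean–Stark; crystallisation from petroleum ether, mother liquor re-equilibrated with acid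
Reagents that add atoms: none
Why: Acid-catalysed acetalisation of the pseudo-acid gives both acetal epimers, and crystallisation-induced epimerisation should deliver the 5S diastereomer (mirror image of the familiar l-menthol case).

**Step 2**
Reactants: 4 2-bromoprop-2-en-1-ol; 5 2-(bromomethyl)naphthalene
Product: 6 2-{[(2-bromoprop-2-en-1-yl)oxy]methyl}naphthalene
Conditions: NaH, THF, 0 °C; then 5, Bu4NI (cat.), rt
Reagents that add atoms: none
Why: Williamson etherification of the allylic alkoxide with a reactive benzylic-type bromide.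

**Step 3**
Reactants: 3 (5S)-5-(Men-oxy)furan-2(5H)-one; 6 NAP ether of 2-bromoallyl alcohol
Product: 10 all-trans lactone (C9 O-Men, C10 alkenyl bearing C20 O-NAP, C1 methyl), via alkenyllithium 7 (not isolated), via lithium dialkenylcuprate 8 (not isolated), via lithium lactone enolate 9 (not isolated)
Conditions: 6, t-BuLi, Et2O, −78 °C; CuBr·SMe2; then 3, −78 °C; MeI, HMPA, −78 → −20 °C
Reagents that add atoms: iodomethane CI
Why: Cuprate 1,4-addition to the butenolide occurs anti to the C9 menthyloxy group and sets C10, and the enolate is methylated anti to the new C10 substituent (tandem conjugate addition–alkylation; C1 is re-set in step 4).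

**Step 4**
Reactants: 10 all-trans lactone
Product: 12 α-formyl lactone with quaternary C1 (formyl C14 trans, methyl cis to the C10 alkenyl group), via lithium enolate 11 (not isolated)
Conditions: LDA, THF, −78 °C; HCO2Et, −78 °C; AcOH quench at −78 °C
Reagents that add atoms: ethyl formate CCOC=O
Why: C-formylation of the tetrasubstituted lactone enolate (crossed Claisen condensation) takes place on the face anti to the C10 alkenyl group, which fixes the quaternary C1 centre.

**Step 5**
Reactants: 12 α-formyl lactone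
Product: 13 (14S)-homoallylic alcohol
Conditions: (−)-Ipc2BOMe [(+)-α-pinene series], allylMgBr, Et2O, 0 °C → rt; then 12, −78 °C; ethanolamine work-up
Reagents that add atoms: B-allyldiisopinocampheylborane C=CCB(C1CC2CC(C1C)C2(C)C)C1CC2CC(C1C)C2(C)C
Why: Brown allylboration through a chair six-membered transition state delivers allyl to the Si face of the non-enolisable aldehyde and sets C14 as S under reagent control.

**Step 6**
Reactants: 13 (14S)-homoallylic alcohol
Product: 14 trans-fused cyclohexene–lactone acetal (C11=C12)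
Conditions: Grubbs II (5 mol %), CH2Cl2 (5 mM), 40 °C
Reagents that add atoms: none
Why: Ring-closing metathesis of the terminal alkene with the 1,1-disubstituted alkene forms the trisubstituted C11=C12 cyclohexene with loss of ethene.

**Step 7**
Reactants: 14 trans-fused cyclohexene–lactone acetal
Product: 15 triol (14-OH, C2 CH2OH on C1, C9 CH2OH on C10)
Conditions: LiAlH4, THF, 0 °C → rt
Reagents that add atoms: none
Why: Hydride reduction opens the acylal-type lactone, reduces C2 and (after collapse of the hemiacetal) C9 to primary alcohols and releases the menthol auxiliary.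

**Step 8**
Reactants: 15 triol
Product: 16 O14/O2 acetonide with free C9 alcohol
Conditions: Me2C(OMe)2, PPTS (cat.), CH2Cl2, rt; then MeOH (brief) to cleave any mixed ketal
Reagents that add atoms: 2,2-dimethoxypropane COC(C)(C)OC
Why: Thermodynamic ketalisation favours the six-membered 1,3-dioxane of the cis-1,3-diol over the seven-membered alternatives, which leaves only the C9 hydroxyl free.

**Step 9**
Reactants: 16 acetonide alcohol
Product: 17 C9 aldehyde
Conditions: DMP, NaHCO3, CH2Cl2, 0 °C → rt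
Reagents that add atoms: none
Why: Buffered Dess–Martin oxidation should give the β,γ-unsaturated aldehyde without epimerising C10 or moving the C11=C12 alkene.

**Step 10**
Reactants: 18 3,4-dimethoxybenzyl alcohol; 19 bromoacetic acid
Product: 20 2-[(3,4-dimethoxybenzyl)oxy]acetic acid
Conditions: NaH (excess), THF, 0 °C → reflux; aq. HCl
Reagents that add atoms: none
Why: Williamson etherification of the alkoxide with sodium bromoacetate.

**Step 11**
Reactants: 20 DMB-glycolic acid; 21 (S)-4-benzyl-1,3-thiazolidine-2-thione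
Product: 22 N-(DMB-oxyacetyl) thiazolidinethione
Conditions: EDC·HCl, DMAP (cat.), CH2Cl2, 0 °C → rt
Reagents that add atoms: none
Why: Carbodiimide-mediated N-acylation of the auxiliary.

**Step 12**
Reactants: 22 N-(DMB-oxyacetyl) thiazolidinethione; 17 C9 aldehyde
Product: 24 syn-aldol adduct (8S,9R; 9-OH, 8-ODMB), via chlorotitanium enolate 23 (not isolated)
Conditions: 22, TiCl4, i-Pr2NEt, NMP, CH2Cl2, −78 °C; then 17, −78 → −40 °C
Reagents that add atoms: none
Why: The titanium-mediated glycolate aldol (Evans-syn) proceeds through a closed Zimmerman–Traxler transition state of the Z-enolate whose face is fixed by the benzyl group, which sets C8 as S (the relay centre for C7) and C9 as R.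

**Step 13**
Reactants: 24 syn-aldol adduct
Product: 25 9-O-TBS ether
Conditions: TBSOTf, 2,6-lutidine, CH2Cl2, −78 → 0 °C
Reagents that add atoms: tert-butyldimethylsilyl triflate CC(C)(C)[Si](C)(C)OS(=O)(=O)C(F)(F)F
Why: Silylation of the hindered secondary alcohol with a silyl triflate.

**Step 14**
Reactants: 25 9-O-TBS ether
Product: 26 C7 aldehyde (8-ODMB, 9-OTBS)
Conditions: DIBAL-H, CH2Cl2, −78 °C; Rochelle salt
Reagents that add atoms: none
Why: The activated N-acyl thiazolidinethione is reduced to a stable aluminium hemiaminal that releases the aldehyde and the auxiliary on work-up (reductive auxiliary cleavage), leaving C8 untouched.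

**Step 15**
Reactants: 27 prop-2-yn-1-ol
Product: 29 (Z)-3-iodo-2-methylprop-2-en-1-ol, via alkenylmagnesium alkoxide 28 (not isolated)
Conditions: MeMgBr, CuI (10 mol %), THF, −10 °C → rt; then I2, −78 → 0 °C
Reagents that add atoms: methylmagnesium bromide C[Mg]Br; iodine II
Why: Alkoxide-directed copper-catalysed anti-carbomagnesiation gives the chelated alkenylmagnesium, and iodinolysis with retention gives the Z iodide.

**Step 16**
Reactants: 29 (Z)-3-iodo-2-methylprop-2-en-1-ol
Product: 30 triethylsilyl ether of 29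
Conditions: TESCl, imidazole, CH2Cl2, 0 °C
Reagents that add atoms: chlorotriethylsilane CC[Si](Cl)(CC)CC
Why: Silylation of a primary allylic alcohol.

**Step 17**
Reactants: 30 (Z)-alkenyl iodide TES ether; 26 C7 aldehyde
Product: 33 (7S)-allylic alcohol with Z-C5=C6, via alkenyllithium 31 (not isolated), via alkenylmagnesium bromide 32 (not isolated)
Conditions: 30, t-BuLi, Et2O, −78 °C; MgBr2·OEt2; then 26 precomplexed with MgBr2·OEt2, CH2Cl2, −78 °C
Reagents that add atoms: none
Why: In the Cram-chelate addition magnesium bridges the aldehyde oxygen and the C8 benzyl-type ether, the configurationally stable Z-alkenyl nucleophile attacks anti to the C9 branch, and C7 is set as S.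

**Step 18**
Reactants: 33 (7S)-allylic alcohol; 34 2-bromopropanoyl bromide
Product: 35 7-O-(2-bromopropanoyl) ester (epimers at CHBr)
Conditions: pyridine, DMAP (cat.), CH2Cl2, −20 → 0 °C
Reagents that add atoms: none
Why: O-acylation with an acid bromide; the bromine-bearing centre is lost on enolate formation in step 21.

**Step 19**
Reactants: 35 bromopropanoate
Product: 36 C8 alcohol
Conditions: DDQ, CH2Cl2/pH 7 buffer, 0 °C
Reagents that add atoms: none
Why: Oxidative cleavage of the electron-rich 3,4-dimethoxybenzyl ether by DDQ is much faster than that of the naphthylmethyl ether at C20.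

**Step 20**
Reactants: 36 C8 alcohol
Product: 37 C8 ketone (α-acyloxy ketone)
Conditions: DMP, NaHCO3, CH2Cl2, rt
Reagents that add atoms: none
Why: Buffered Dess–Martin oxidation of the only free hydroxyl.

**Step 21**
Reactants: 37 C8 ketone
Product: 39 β-hydroxy γ-lactone (7-alkenyl, 8-OH and 17-methyl cis; C9 trans), via samarium ester enolate 38 (not isolated)
Conditions: SmI2, THF, −78 °C
Reagents that add atoms: none
Why: The intramolecular samarium Reformatsky reaction reduces the C–Br bond and the Sm(III) enolate adds to the neighbouring ketone in a five-membered closure in which the bulky C9 branch should sit trans to the C7 alkenyl group and to the C17 methyl (the latter is also the thermodynamic epimer, reachable with DBU).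

**Step 22**
Reactants: 39 β-hydroxy γ-lactone
Product: 40 8-O-TES ether
Conditions: TESOTf, 2,6-lutidine, CH2Cl2, −78 → 0 °C
Reagents that add atoms: triethylsilyl triflate CC[Si](CC)(CC)OS(=O)(=O)C(F)(F)F
Why: Silyl triflate silylation of the tertiary alcohol.

**Step 23**
Reactants: 40 8-O-TES ether
Product: 41 triol (14-OH, C2 CH2OH, C4 CH2OH)
Conditions: PPTS, MeOH/CH2Cl2, rt
Reagents that add atoms: none
Why: Mild acid methanolysis should remove the acetonide and the primary allylic TES ether while the tertiary TES and the hindered secondary TBS ethers stay.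

**Step 24**
Reactants: 41 triol
Product: 42 Z-allylic chloride diol
Conditions: NCS, Me2S, CH2Cl2, −20 → 0 °C
Reagents that add atoms: N-chlorosuccinimide O=C1CCC(=O)N1Cl
Why: Corey–Kim chlorination converts only the allylic alkoxysulfonium salt into the chloride by direct SN2 attack of chloride, so the Z geometry and the other two hydroxyls are kept.

**Step 25**
Reactants: 42 Z-allylic chloride diol
Product: 43 C2 aldehyde with free 14-OH
Conditions: TEMPO (cat.), PhI(OAc)2, CH2Cl2, rt
Reagents that add atoms: none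
Why: The oxoammonium (TEMPO/BAIB) oxidation is selective for the primary alcohol over the secondary one.

**Step 26**
Reactants: 43 C2 aldehyde
Product: 44 14-acetate aldehyde
Conditions: Ac2O, pyridine, DMAP (cat.), CH2Cl2, 0 °C → rt
Reagents that add atoms: acetic anhydride CC(=O)OC(C)=O
Why: DMAP-catalysed acetylation of the secondary alcohol; the aldehyde has no α-hydrogen and cannot eliminate.

**Step 27**
Reactants: 45 methyl phenyl sulfone; 44 14-acetate aldehyde
Product: 47 β-hydroxy sulfone (C2 epimers), via sulfonylmethyllithium 46 (not isolated)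
Conditions: 45, n-BuLi, THF, −78 °C; then 44, −78 °C; AcOH quench at −78 °C
Reagents that add atoms: none
Why: 1,2-Addition of the α-sulfonyl carbanion to the aldehyde is far faster than attack on acetate, lactone or allylic chloride at −78 °C.

**Step 28**
Reactants: 47 β-hydroxy sulfone
Product: 48 seco β-keto sulfone with Z-allylic chloride
Conditions: DMP, NaHCO3, CH2Cl2, rt
Reagents that add atoms: none
Why: Dess–Martin oxidation of the β-hydroxy sulfone gives the β-keto sulfone and removes the C2 epimer mixture.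

**Step 29**
Reactants: 48 seco β-keto sulfone
Product: 50 ten-membered α-sulfonyl C2 ketone (C3 epimers), via caesium enolate 49 (not isolated)
Conditions: Cs2CO3, Bu4NI (cat.), MeCN, 50 °C, slow addition to about 1 mM
Reagents that add atoms: none
Why: Cs2CO3 deprotonates the β-keto sulfone (the only acidic C–H, since C1 is quaternary and C9 is a silylated carbinol) and the soft caesium enolate 49 displaces chloride at the primary allylic C4 by SN2 (through the iodide under Bu4NI catalysis), forming C3–C4. The closest known reaction type is the high-dilution macrocyclic C-alkylation of β-keto sulfones and β-keto esters with allylic halides used for ten- to fourteen-membered terpenoid carbocycles. The ten-membered ring C1–C10 closes in the exo-tet mode at an sp3 carbon, with the cis C5=C6 alkene and the trans C1/C10 substitution of the cyclohexene bringing the two ends together. The new C3 centre is not controlled (both epimers interconvert through the enolate and are carried on together), because the sulfone is removed in step 30. C- over O-alkylation is secured by the soft sulfonyl-stabilised enolate and the iodide leaving group, and SN2 over SN2′ by the unhindered primary C4 against the trisubstituted C6, attack at which would give a strained eight-membered ring. The Z geometry is untouched in a direct SN2 step, and silylation of O8 and O9 removes the competing six- and seven-membered ether closures.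

**Step 30**
Reactants: 50 α-sulfonyl ketone
Product: 51 ten-membered C2 ketone
Conditions: SmI2, THF/MeOH, −78 °C
Reagents that add atoms: none
Why: Reductive desulfonylation of the α-sulfonyl ketone by single-electron transfer gives the samarium enolate, which is protonated by methanol.

**Step 31**
Reactants: 51 C2 ketone
Product: 52 (2S)-alcohol
Conditions: (R)-Me-CBS, catecholborane, toluene, −78 → −40 °C
Reagents that add atoms: none
Why: In the Corey–Bakshi–Shibata reduction the quaternary C1 acts as the large and the C3 methylene as the small group, so the (R)-oxazaborolidine should deliver hydride to give the 2S carbinol under reagent control.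

**Step 32**
Reactants: 52 (2S)-alcohol
Product: 53 2,14-diacetate
Conditions: Ac2O, DMAP, pyridine, rt
Reagents that add atoms: acetic anhydride CC(=O)OC(C)=O
Why: DMAP-catalysed acetylation of the only free hydroxyl.

**Step 33**
Reactants: 53 2,14-diacetate
Product: 54 8,9-diol
Conditions: HF·pyridine, pyridine, THF, 0 → 40 °C
Reagents that add atoms: none
Why: Fluoride-mediated cleavage of the tertiary TES and the hindered secondary TBS ether, which acetates, lactone and the NAP ether tolerate.

**Step 34**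
Reactants: 54 8,9-diol
Product: 55 9-ketone (20-O-NAP ether of the target)
Conditions: DMP, NaHCO3, CH2Cl2, 0 °C → rt
Reagents that add atoms: none
Why: Dess–Martin oxidation of the secondary alcohol of the secondary/tertiary diol gives the α-hydroxy ketone without glycol cleavage, and the buffer protects the epimerisable C10.

**Step 35**
Reactants: 55 20-O-NAP ether
Product: 56 CNP0140109.1
Conditions: DDQ, CH2Cl2/pH 7 buffer, rt
Reagents that add atoms: none
Why: Oxidative cleavage of the naphthylmethyl ether by DDQ frees the primary allylic alcohol under neutral conditions.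

**Compound list**

1 | 5-hydroxyfuran-2(5H)-one (racemic) | OC1OC(=O)C=C1 | starting material
2 | (1S,2R,5S)-(+)-menthol | CC(C)[C@H]1CC[C@H](C)C[C@@H]1O | starting material
3 | (5S)-5-{[(1S,2R,5S)-2-isopropyl-5-methylcyclohexyl]oxy}furan-2(5H)-one | CC(C)[C@H]1CC[C@H](C)C[C@@H]1O[C@H]2OC(=O)C=C2 | intermediate
4 | 2-bromoprop-2-en-1-ol | OCC(Br)=C | starting material
5 | 2-(bromomethyl)naphthalene | BrCc1ccc2ccccc2c1 | starting material
6 | 2-{[(2-bromoprop-2-en-1-yl)oxy]methyl}naphthalene | C=C(Br)COCc1ccc2ccccc2c1 | intermediate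
7 | [3-(naphthalen-2-ylmethoxy)prop-1-en-2-yl]lithium | [Li]C(=C)COCc1ccc2ccccc2c1 | intermediate (not isolated)
8 | lithium bis[3-(naphthalen-2-ylmethoxy)prop-1-en-2-yl]cuprate | [Li+].C=C(COCc1ccc2ccccc2c1)[Cu-]C(=C)COCc1ccc2ccccc2c1 | intermediate (not isolated)
9 | lithium enolate of the 1,4-adduct (C10 alkenyl trans to C9 O-Men) | CC(C)[C@H]1CC[C@H](C)C[C@@H]1O[C@H]2OC(O[Li])=C[C@@H]2C(=C)COCc3ccc4ccccc4c3 | intermediate (not isolated)
10 | all-trans 3-methyl-4-[3-(NAP-oxy)prop-1-en-2-yl]-5-(Men-oxy)dihydrofuran-2(3H)-one (furanone C3/C4/C5 = C1/C10/C9) | CC(C)[C@H]1CC[C@H](C)C[C@@H]1O[C@H]2OC(=O)[C@@H](C)[C@@H]2C(=C)COCc3ccc4ccccc4c3 | intermediate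
11 | lithium enolate of 10 | CC(C)[C@H]1CC[C@H](C)C[C@@H]1O[C@H]2OC(O[Li])=C(C)[C@@H]2C(=C)COCc3ccc4ccccc4c3 | intermediate (not isolated)
12 | 3-formyl-3-methyl lactone, quaternary C1 with CHO (C14) trans and CH3 cis to the C10 alkenyl group | CC(C)[C@H]1CC[C@H](C)C[C@@H]1O[C@H]2OC(=O)[C@@](C)(C=O)[C@@H]2C(=C)COCc3ccc4ccccc4c3 | intermediate
13 | (14S)-1-hydroxybut-3-enyl lactone | CC(C)[C@H]1CC[C@H](C)C[C@@H]1O[C@H]2OC(=O)[C@@](C)([C@@H](O)CC=C)[C@@H]2C(=C)COCc3ccc4ccccc4c3 | intermediate
14 | trans-fused cyclohexene–γ-lactone acetal (C11=C12, 20-O-NAP, 14S-OH, C9 O-Men) | CC(C)[C@H]1CC[C@H](C)C[C@@H]1O[C@H]2OC(=O)[C@@]3(C)[C@@H](O)CC=C(COCc4ccc5ccccc5c4)[C@H]23 | intermediate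
15 | cyclohexene triol: 14S-OH, C1 (CH3 trans to O14, CH2OH = C2 cis to O14), C10 CH2OH (= C9) cis to the C1 methyl, C11 CH2O-NAP | O[C@H]1CC=C(COCc2ccc3ccccc3c2)[C@H](CO)[C@@]1(C)CO | intermediate
16 | O14/O2 acetonide of 15 (cis-fused 1,3-dioxane), free C9 CH2OH | CC1(C)O[C@H]2CC=C(COCc3ccc4ccccc4c3)[C@H](CO)[C@@]2(C)CO1 | intermediate
17 | C9 aldehyde of 16 | CC1(C)O[C@H]2CC=C(COCc3ccc4ccccc4c3)[C@H](C=O)[C@@]2(C)CO1 | intermediate
18 | 3,4-dimethoxybenzyl alcohol | COc1ccc(CO)cc1OC | starting material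
19 | bromoacetic acid | OC(=O)CBr | starting material
20 | 2-[(3,4-dimethoxybenzyl)oxy]acetic acid | COc1ccc(COCC(=O)O)cc1OC | intermediate
21 | (S)-4-benzyl-1,3-thiazolidine-2-thione | S=C1N[C@@H](Cc2ccccc2)CS1 | starting material
22 | (S)-4-benzyl-3-{2-[(3,4-dimethoxybenzyl)oxy]acetyl}-1,3-thiazolidine-2-thione | COc1ccc(COCC(=O)N2[C@@H](Cc3ccccc3)CSC2=S)cc1OC | intermediate
23 | chlorotitanium (Z)-enolate of 22 | COc1ccc(CO/C=C(\O[Ti](Cl)(Cl)Cl)N2[C@@H](Cc3ccccc3)CSC2=S)cc1OC | intermediate (not isolated)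
24 | syn-aldol adduct (8S,9R): 9-OH, 8-ODMB, C7 acyl thiazolidinethione | CC1(C)O[C@H]2CC=C(COCc3ccc4ccccc4c3)[C@H]([C@@H](O)[C@H](OCc5ccc(OC)c(OC)c5)C(=O)N6[C@@H](Cc7ccccc7)CSC6=S)[C@@]2(C)CO1 | intermediate
25 | 9-O-TBS ether of 24 | CC1(C)O[C@H]2CC=C(COCc3ccc4ccccc4c3)[C@H]([C@@H](O[Si](C)(C)C(C)(C)C)[C@H](OCc5ccc(OC)c(OC)c5)C(=O)N6[C@@H](Cc7ccccc7)CSC6=S)[C@@]2(C)CO1 | intermediate
26 | C7 aldehyde (8S-ODMB, 9R-OTBS) | CC1(C)O[C@H]2CC=C(COCc3ccc4ccccc4c3)[C@H]([C@@H](O[Si](C)(C)C(C)(C)C)[C@H](OCc5ccc(OC)c(OC)c5)C=O)[C@@]2(C)CO1 | intermediate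
27 | prop-2-yn-1-ol | C#CCO | starting material
28 | (Z)-3-(bromomagnesio)-2-methylprop-2-en-1-olate magnesium bromide | Br[Mg]/C=C(/C)CO[Mg]Br | intermediate (not isolated)
29 | (Z)-3-iodo-2-methylprop-2-en-1-ol | I/C=C(/C)CO | intermediate
30 | triethyl{[(Z)-3-iodo-2-methylprop-2-en-1-yl]oxy}silane | I/C=C(/C)CO[Si](CC)(CC)CC | intermediate
31 | (Z)-alkenyllithium from 30 | [Li]/C=C(/C)CO[Si](CC)(CC)CC | intermediate (not isolated)
32 | (Z)-alkenylmagnesium bromide from 30 | Br[Mg]/C=C(/C)CO[Si](CC)(CC)CC | intermediate (not isolated)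
33 | (7S)-allylic alcohol: 7-OH, 8-ODMB, 9-OTBS, Z-C5=C6, 4-OTES | CC1(C)O[C@H]2CC=C(COCc3ccc4ccccc4c3)[C@H]([C@@H](O[Si](C)(C)C(C)(C)C)[C@H](OCc5ccc(OC)c(OC)c5)[C@H](/C=C(/C)CO[Si](CC)(CC)CC)O)[C@@]2(C)CO1 | intermediate
34 | 2-bromopropanoyl bromide (racemic) | CC(Br)C(=O)Br | starting material
35 | 7-O-(2-bromopropanoyl) ester of 33 (epimers at CHBr) | CC1(C)O[C@H]2CC=C(COCc3ccc4ccccc4c3)[C@H]([C@@H](O[Si](C)(C)C(C)(C)C)[C@H](OCc5ccc(OC)c(OC)c5)[C@H](/C=C(/C)CO[Si](CC)(CC)CC)OC(=O)C(C)Br)[C@@]2(C)CO1 | intermediate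
36 | C8 alcohol (DMB removed) | CC1(C)O[C@H]2CC=C(COCc3ccc4ccccc4c3)[C@H]([C@@H](O[Si](C)(C)C(C)(C)C)[C@H](O)[C@H](/C=C(/C)CO[Si](CC)(CC)CC)OC(=O)C(C)Br)[C@@]2(C)CO1 | intermediate
37 | C8 ketone, 7-O-(2-bromopropanoyl) | CC1(C)O[C@H]2CC=C(COCc3ccc4ccccc4c3)[C@H]([C@@H](O[Si](C)(C)C(C)(C)C)C(=O)[C@H](/C=C(/C)CO[Si](CC)(CC)CC)OC(=O)C(C)Br)[C@@]2(C)CO1 | intermediate
38 | samarium(III) ester enolate of 37 | CC1(C)O[C@H]2CC=C(COCc3ccc4ccccc4c3)[C@H]([C@@H](O[Si](C)(C)C(C)(C)C)C(=O)[C@H](/C=C(/C)CO[Si](CC)(CC)CC)OC(O[Sm](I)I)=CC)[C@@]2(C)CO1 | intermediate (not isolated)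
39 | β-hydroxy γ-lactone: 7-alkenyl, 8-OH and 17-CH3 mutually cis, C9 trans; 9-OTBS, 4-OTES, acetonide | CC1(C)O[C@H]2CC=C(COCc3ccc4ccccc4c3)[C@H]([C@@H](O[Si](C)(C)C(C)(C)C)[C@@]5(O)[C@H](/C=C(/C)CO[Si](CC)(CC)CC)OC(=O)[C@@H]5C)[C@@]2(C)CO1 | intermediate
40 | 8-O-TES ether of 39 | CC1(C)O[C@H]2CC=C(COCc3ccc4ccccc4c3)[C@H]([C@@H](O[Si](C)(C)C(C)(C)C)[C@@]5(O[Si](CC)(CC)CC)[C@H](/C=C(/C)CO[Si](CC)(CC)CC)OC(=O)[C@@H]5C)[C@@]2(C)CO1 | intermediate
41 | triol: 14-OH, C2 CH2OH, C4 CH2OH (8-OTES, 9-OTBS, 20-ONAP) | O[C@H]1CC=C(COCc2ccc3ccccc3c2)[C@H]([C@@H](O[Si](C)(C)C(C)(C)C)[C@@]4(O[Si](CC)(CC)CC)[C@H](/C=C(/C)CO)OC(=O)[C@@H]4C)[C@@]1(C)CO | intermediate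
42 | Z-allylic C4 chloride diol | O[C@H]1CC=C(COCc2ccc3ccccc3c2)[C@H]([C@@H](O[Si](C)(C)C(C)(C)C)[C@@]4(O[Si](CC)(CC)CC)[C@H](/C=C(/C)CCl)OC(=O)[C@@H]4C)[C@@]1(C)CO | intermediate
43 | C2 aldehyde, 14-OH | O[C@H]1CC=C(COCc2ccc3ccccc3c2)[C@H]([C@@H](O[Si](C)(C)C(C)(C)C)[C@@]4(O[Si](CC)(CC)CC)[C@H](/C=C(/C)CCl)OC(=O)[C@@H]4C)[C@@]1(C)C=O | intermediate
44 | C2 aldehyde, 14-OAc | CC(=O)O[C@H]1CC=C(COCc2ccc3ccccc3c2)[C@H]([C@@H](O[Si](C)(C)C(C)(C)C)[C@@]4(O[Si](CC)(CC)CC)[C@H](/C=C(/C)CCl)OC(=O)[C@@H]4C)[C@@]1(C)C=O | intermediate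
45 | methyl phenyl sulfone | CS(=O)(=O)c1ccccc1 | starting material
46 | (phenylsulfonyl)methyllithium | [Li]CS(=O)(=O)c1ccccc1 | intermediate (not isolated)
47 | β-hydroxy sulfone (C2 epimers) | CC(=O)O[C@H]1CC=C(COCc2ccc3ccccc3c2)[C@H]([C@@H](O[Si](C)(C)C(C)(C)C)[C@@]4(O[Si](CC)(CC)CC)[C@H](/C=C(/C)CCl)OC(=O)[C@@H]4C)[C@@]1(C)C(O)CS(=O)(=O)c5ccccc5 | intermediate
48 | seco β-keto sulfone with Z-allylic chloride and complete lactone (14-OAc, 9-OTBS, 8-OTES, 20-ONAP) | CC(=O)O[C@H]1CC=C(COCc2ccc3ccccc3c2)[C@H]([C@@H](O[Si](C)(C)C(C)(C)C)[C@@]4(O[Si](CC)(CC)CC)[C@H](/C=C(/C)CCl)OC(=O)[C@@H]4C)[C@@]1(C)C(=O)CS(=O)(=O)c5ccccc5 | intermediate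
49 | caesium enolate of 48 | CC(=O)O[C@H]1CC=C(COCc2ccc3ccccc3c2)[C@H]([C@@H](O[Si](C)(C)C(C)(C)C)[C@@]4(O[Si](CC)(CC)CC)[C@H](/C=C(/C)CCl)OC(=O)[C@@H]4C)[C@@]1(C)C(=O)[CH-]S(=O)(=O)c5ccccc5.[Cs+] | intermediate (not isolated)
50 | ten-membered α-sulfonyl C2 ketone (C3 epimers) | CC(=O)O[C@H]1CC=C(COCc4ccc5ccccc5c4)[C@@H]2[C@@H](O[Si](C)(C)C(C)(C)C)[C@@]3(O[Si](CC)(CC)CC)[C@H](/C=C(/C)CC(S(=O)(=O)c6ccccc6)C(=O)[C@]21C)OC(=O)[C@@H]3C | intermediate
51 | ten-membered C2 ketone | CC(=O)O[C@H]1CC=C(COCc4ccc5ccccc5c4)[C@@H]2[C@@H](O[Si](C)(C)C(C)(C)C)[C@@]3(O[Si](CC)(CC)CC)[C@H](/C=C(/C)CCC(=O)[C@]21C)OC(=O)[C@@H]3C | intermediate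
52 | (2S)-alcohol | CC(=O)O[C@H]1CC=C(COCc4ccc5ccccc5c4)[C@@H]2[C@@H](O[Si](C)(C)C(C)(C)C)[C@@]3(O[Si](CC)(CC)CC)[C@H](/C=C(/C)CC[C@H](O)[C@]21C)OC(=O)[C@@H]3C | intermediate
53 | 2,14-diacetate (9-OTBS, 8-OTES, 20-ONAP) | CC(=O)O[C@H]1CC=C(COCc4ccc5ccccc5c4)[C@@H]2[C@@H](O[Si](C)(C)C(C)(C)C)[C@@]3(O[Si](CC)(CC)CC)[C@H](/C=C(/C)CC[C@H](OC(C)=O)[C@]21C)OC(=O)[C@@H]3C | intermediate
54 | 8,9-diol | CC(=O)O[C@H]1CC=C(COCc4ccc5ccccc5c4)[C@@H]2[C@@H](O)[C@@]3(O)[C@H](/C=C(/C)CC[C@H](OC(C)=O)[C@]21C)OC(=O)[C@@H]3C | intermediate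
55 | 9-ketone, 20-O-NAP ether of the target | CC(=O)O[C@H]1CC=C(COCc4ccc5ccccc5c4)[C@@H]2C(=O)[C@@]3(O)[C@H](/C=C(/C)CC[C@H](OC(C)=O)[C@]21C)OC(=O)[C@@H]3C | intermediate
56 | CNP0140109.1 | CC(=O)O[C@H]1CC=C(CO)[C@@H]2C(=O)[C@@]3(O)[C@H](/C=C(/C)CC[C@H](OC(C)=O)[C@]21C)OC(=O)[C@@H]3C | target

**Totals**

Total step count: 35. Longest linear sequence: 30 steps (1, 3–9, 12–14, 17–35).

**Steps most likely to fail**

Step 29. The slow medium-ring closure may lose to intermolecular alkylation or to O-alkylation of the enolate. The fallback changes the mode of activation from an uncatalysed SN2 displacement to a palladium-catalysed Tsuji–Trost allylic alkylation. It sets out from keto sulfone 48, whose allylic chloride is ionised by Pd(PPh3)4/dppe to a π-allylpalladium complex. The sulfonyl enolate (Cs2CO3, THF, reflux, high dilution) attacks the unsubstituted C4 terminus, and the ring size should hold the cis alkene. The route is rejoined at macrocycle 50, and no new compound is made (F0).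

Step 21. The intramolecular samarium aldol may show poor facial selectivity at C8, or the C7–O bond of the α-acyloxy ketone may be cleaved reductively. The fallback forms the C8–C17 bond intermolecularly under chelation control and sets out from ketone 37. The 2-bromopropanoyl group is taken off with thiourea (NaHCO3, EtOH/THF, rt; sulfur displaces bromide and the ester is expelled as a thiazolinone) to give α-hydroxy ketone F1. F1 is then treated with an excess of the zinc enolate made from ethyl 2-bromopropanoate and zinc (THF, 0 °C). The C7 alkoxide and the C8 carbonyl chelate zinc (Cram chelate), so the enolate should add anti to the C7 alkenyl group to give hydroxy ester F2. F2 lactonises onto O7 on warming (C17 is equilibrated with DBU if needed) and rejoins the route at lactone 39.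

Step 27. The acetyl group may migrate from O14 to the new C2 alkoxide, or the carbanion may attack the acetate. The fallback replaces the aldehyde addition by a Claisen-type C-acylation, in which no alkoxide is formed, and sets out from aldehyde 44. Pinnick oxidation (NaClO2, NaH2PO4, 2-methylbut-2-ene, t-BuOH/H2O) gives carboxylic acid F3. 1-Chloro-N,N,2-trimethylprop-1-en-1-amine (CH2Cl2, 0 °C) converts it into acid chloride F4 under neutral conditions. F4 is added at −78 °C to two equivalents of lithiated sulfone 46; the product is deprotonated at once and is thereby protected from further attack. This returns directly to keto sulfone 48 and makes step 28 unnecessary.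

**Further compounds**

F0 | step 29 | none | none
F1 | step 21 | α-hydroxy ketone (7-OH, C8 ketone, 9-OTBS, 4-OTES, acetonide) | CC1(C)O[C@H]2CC=C(COCc3ccc4ccccc4c3)[C@H]([C@@H](O[Si](C)(C)C(C)(C)C)C(=O)[C@H](/C=C(/C)CO[Si](CC)(CC)CC)O)[C@@]2(C)CO1
F2 | step 21 | ethyl 2-methyl-3-hydroxy ester at C8 (open-chain precursor of lactone 39) | CC1(C)O[C@H]2CC=C(COCc3ccc4ccccc4c3)[C@H]([C@@H](O[Si](C)(C)C(C)(C)C)[C@](O)([C@@H](C)C(=O)OCC)[C@H](/C=C(/C)CO[Si](CC)(CC)CC)O)[C@@]2(C)CO1
F3 | step 27 | C2 carboxylic acid (14-OAc) | CC(=O)O[C@H]1CC=C(COCc2ccc3ccccc3c2)[C@H]([C@@H](O[Si](C)(C)C(C)(C)C)[C@@]4(O[Si](CC)(CC)CC)[C@H](/C=C(/C)CCl)OC(=O)[C@@H]4C)[C@@]1(C)C(=O)O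
F4 | step 27 | C2 acid chloride (14-OAc) | CC(=O)O[C@H]1CC=C(COCc2ccc3ccccc3c2)[C@H]([C@@H](O[Si](C)(C)C(C)(C)C)[C@@]4(O[Si](CC)(CC)CC)[C@H](/C=C(/C)CCl)OC(=O)[C@@H]4C)[C@@]1(C)C(=O)Cl
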